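**Plan**

- **Cuts:** both CH2OH carbons go back to esters. The C5–vinyl bond goes back to a Mizoroki–Heck coupling of a C5 aryl triflate. O1–C7a and C3–C3a are cut together, which frees a β-hydroxy ester and a six-membered ring.
- **Enabling feature:** O1–C2–C3 is the oxygen/α-carbon pair of an aldol-type β-hydroxy ester, a 1,3-dinucleophile. C7a and C3a are neighbours in the benzo ring, whose only other substituent sits at C5, para to C7a. At the quinone monoketal oxidation level C7a is the ketal carbon, C3a the enone β-carbon (polarity reversed against the aryl ether) and C5 the carbonyl carbon, so the ring is a symmetric 1,2-dielectrophile.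
- **Forward order:** asymmetric hydrogenation; dianion plus quinone monoketal annulation, which closes the dihydrofuran ring and restores the benzene ring; C3 epimerization; triflation of the helper oxygen at C5; Heck chain attachment; global ester reduction.
- **Stereochemistry:** C2 comes from the ruthenium/(S)-BINAP hydrogenation and its C–O bond is never broken afterwards. C3 is set by thermodynamic relay from C2 (trans). The E alkene comes from the Heck reaction.

Key step: step 2

Remark: benzofuran numbering (O1, C2, C3, C3a, C4 to C7, C7a) is used for the target and for the same atoms in every precursor. Ethyl 3,4,5-trimethoxybenzoylacetate, 4,4-dimethoxycyclohexa-2,5-dienone and methyl acrylate are taken as commercial.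

Step 1
Reactants: 1 ethyl 3-oxo-3-(3,4,5-trimethoxyphenyl)propanoate
Product: 2 ethyl (R)-3-hydroxy-3-(3,4,5-trimethoxyphenyl)propanoate
Conditions: H2 (50 bar), [RuCl(C6H6)((S)-BINAP)]Cl (0.5 mol %), EtOH, 60 °C
Reagents that add atoms: none
Why: Noyori asymmetric hydrogenation of a β-keto ester, in which the substrate chelates divalent ruthenium through its ketone and ester oxygens and the (S)-BINAP environment directs hydride to the face that gives the (R)-carbinol of aroylacetates, the future C2.

Step 2
Reactants: 2 ethyl (R)-3-hydroxy-3-(3,4,5-trimethoxyphenyl)propanoate; 3 4,4-dimethoxycyclohexa-2,5-dien-1-one (limiting reagent)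
Product: 7 ethyl (2R,3S)-5-hydroxy-2-(3,4,5-trimethoxyphenyl)-2,3-dihydro-1-benzofuran-3-carboxylate (2,3-cis), via dilithio dianion 4 (not isolated), via Michael adduct 5 (not isolated), via bicyclic mixed ketal 6 (not isolated)
Conditions: LiN(iPr)2 (2.2 equiv), THF, −78 to −20 °C; add to 3·MeAl(OAr)2 [made from AlMe3 and ArOH (2 equiv), Ar = 2,6-tBu2-4-MeC6H2], toluene, −78 °C; then CF3CO2H (excess), −78 °C to rt
Reagents that add atoms: none
Why: Proposed new method: the lithium-chelated dianion 4 attacks through C3 the enone β-carbon of 3, whose carbonyl group is buried by the bulky aluminium bis(aryloxide) so that 1,2-addition is closed off, cold protonation gives 5, acid then ionizes the ketal, the C2 hydroxyl captures the oxocarbenium carbon to give 6, and loss of the second methanol together with the C3a proton restores the benzene ring irreversibly. The closest known reaction types are the Fráter–Seebach alkylation of β-hydroxy ester dianions, the conjugate addition of organolithium reagents to quinone monoketals under the same aluminium reagent and the acid-induced aromatization of quinone monoketal Michael adducts, but their merger with a β-hydroxy ester as C,O-dinucleophile has not been shown. The one ring that closes, the dihydrofuran, forms by 5-exo-trig attack of O1 on the C7a oxocarbenium ion after the intermolecular C3–C3a bond has tied the partners together. C2 is carried over from 2 because its C–O bond is never broken, C3 is set by attack on the enolate face remote from the aryl group of the six-membered lithium chelate (anti adduct, hence 2,3-cis after closure, corrected in step 3), and the centres at C3a and C7a, drawn for one epimer, vanish on aromatization. No regiochemical control is needed, since the mirror plane of 3 through C5 and C7a makes both β-carbons equivalent and fixes the new phenol para to O1. The selectivity that counts is retention of O1 instead of a methoxy group, secured by the tethered hydroxyl trapping the cation faster than it can lose a proton, by the dilution of the released methanol and by the methoxy oxygen being the less hindered and more basic leaving site, while β-elimination and retro-aldol cleavage are held off because oxide is no leaving group in 4 and the aldolate is quenched cold.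

Step 3
Reactants: 7 ethyl (2R,3S)-5-hydroxy-2-(3,4,5-trimethoxyphenyl)-2,3-dihydro-1-benzofuran-3-carboxylate
Product: 8 methyl (2R,3R)-5-hydroxy-2-(3,4,5-trimethoxyphenyl)-2,3-dihydro-1-benzofuran-3-carboxylate (2,3-trans)
Conditions: NaOMe (3 equiv), MeOH, 0 °C to rt; AcOH quench
Reagents that add atoms: sodium methoxide in methanol, C[O-].[Na+]
Why: Thermodynamic epimerization through the ester enolate, with concurrent transesterification by methoxide, should converge on the more stable 2,3-trans ester, so that C3 is set by relay from the untouched C2, while the C5 phenoxide formed first makes O1 a poor leaving group and holds back β-elimination.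

Step 4
Reactants: 8 methyl (2R,3R)-5-hydroxy-2-(3,4,5-trimethoxyphenyl)-2,3-dihydro-1-benzofuran-3-carboxylate
Product: 9 methyl (2R,3R)-5-{[(trifluoromethyl)sulfonyl]oxy}-2-(3,4,5-trimethoxyphenyl)-2,3-dihydro-1-benzofuran-3-carboxylate
Conditions: PhNTf2, Et3N, CH2Cl2, 0 °C to rt
Reagents that add atoms: N-phenylbis(trifluoromethanesulfonimide), O=S(=O)(N(c1ccccc1)S(=O)(=O)C(F)(F)F)C(F)(F)F
Why: O-sulfonylation of the phenol with a mild triflyl donor turns the helper oxygen at C5 into a cross-coupling leaving group without touching either stereocentre.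

Step 5
Reactants: 9 methyl (2R,3R)-5-{[(trifluoromethyl)sulfonyl]oxy}-2-(3,4,5-trimethoxyphenyl)-2,3-dihydro-1-benzofuran-3-carboxylate; 10 methyl acrylate
Product: 11 methyl (2R,3R)-5-[(E)-3-methoxy-3-oxoprop-1-en-1-yl]-2-(3,4,5-trimethoxyphenyl)-2,3-dihydro-1-benzofuran-3-carboxylate
Conditions: Pd(OAc)2 (5 mol %), Ph2P(CH2)3PPh2 (6 mol %), Et3N, DMF, 90 °C
Reagents that add atoms: none
Why: Mizoroki–Heck reaction, in which oxidative addition of the aryl triflate to zerovalent palladium, syn insertion of the acrylate at its unsubstituted carbon and syn β-hydride elimination give the (E)-cinnamate, and triethylamine is too weak a base to disturb the already thermodynamic trans C2/C3 pair.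

Step 6
Reactants: 11 methyl (2R,3R)-5-[(E)-3-methoxy-3-oxoprop-1-en-1-yl]-2-(3,4,5-trimethoxyphenyl)-2,3-dihydro-1-benzofuran-3-carboxylate
Product: 12 (E)-3-[(2R,3S)-3-(hydroxymethyl)-2-(3,4,5-trimethoxyphenyl)-2,3-dihydro-1-benzofuran-5-yl]prop-2-en-1-ol (CNP0077408.1)
Conditions: iBu2AlH (6 equiv), CH2Cl2, −78 to 0 °C
Reagents that add atoms: none
Why: Hydride reduction of both esters with iBu2AlH, which reduces the enoate in the 1,2-sense to the allylic alcohol and leaves the alkene, the benzylic ether and both stereocentres alone (the C3 descriptor changes from R to S only through the priority change from ester to CH2OH).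

**Compound list**

1 | ethyl 3-oxo-3-(3,4,5-trimethoxyphenyl)propanoate | CCOC(=O)CC(=O)c1cc(OC)c(OC)c(OC)c1 | starting material
2 | ethyl (R)-3-hydroxy-3-(3,4,5-trimethoxyphenyl)propanoate | COc1cc([C@H](O)CC(=O)OCC)cc(OC)c1OC | intermediate
3 | 4,4-dimethoxycyclohexa-2,5-dien-1-one | COC1(OC)C=CC(=O)C=C1 | starting material
4 | dilithio dianion of 2 (lithium alkoxide at C2, lithium ester enolate at C3, enolate OLi cis to C2 in a six-membered chelate) | [Li]O/C(OCC)=C\[C@@H](O[Li])c1cc(OC)c(OC)c(OC)c1 | intermediate
5 | ethyl (2S,3R)-2-[(1S)-6,6-dimethoxy-3-oxocyclohex-4-en-1-yl]-3-hydroxy-3-(3,4,5-trimethoxyphenyl)propanoate (anti adduct; ring carbon drawn for one epimer, both converge) | CCOC(=O)[C@H]([C@@H](O)c1cc(OC)c(OC)c(OC)c1)[C@@H]1CC(=O)C=CC1(OC)OC | intermediate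
6 | ethyl (2R,3S,3aS,7aS)-7a-methoxy-5-oxo-2-(3,4,5-trimethoxyphenyl)-2,3,3a,4,5,7a-hexahydro-1-benzofuran-3-carboxylate (cis-fused) | CCOC(=O)[C@@H]1[C@H](c2cc(OC)c(OC)c(OC)c2)O[C@@]2(OC)C=CC(=O)C[C@@H]12 | intermediate
7 | ethyl (2R,3S)-5-hydroxy-2-(3,4,5-trimethoxyphenyl)-2,3-dihydro-1-benzofuran-3-carboxylate (cis) | COc1cc([C@@H]2Oc3ccc(O)cc3[C@@H]2C(=O)OCC)cc(OC)c1OC | intermediate
8 | methyl (2R,3R)-5-hydroxy-2-(3,4,5-trimethoxyphenyl)-2,3-dihydro-1-benzofuran-3-carboxylate (trans) | COc1cc([C@@H]2Oc3ccc(O)cc3[C@H]2C(=O)OC)cc(OC)c1OC | intermediate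
9 | methyl (2R,3R)-5-{[(trifluoromethyl)sulfonyl]oxy}-2-(3,4,5-trimethoxyphenyl)-2,3-dihydro-1-benzofuran-3-carboxylate | COc1cc([C@@H]2Oc3ccc(OS(=O)(=O)C(F)(F)F)cc3[C@H]2C(=O)OC)cc(OC)c1OC | intermediate
10 | methyl acrylate | C=CC(=O)OC | starting material
11 | methyl (2R,3R)-5-[(E)-3-methoxy-3-oxoprop-1-en-1-yl]-2-(3,4,5-trimethoxyphenyl)-2,3-dihydro-1-benzofuran-3-carboxylate | COc1cc([C@@H]2Oc3ccc(/C=C/C(=O)OC)cc3[C@H]2C(=O)OC)cc(OC)c1OC | intermediate
12 | (E)-3-[(2R,3S)-3-(hydroxymethyl)-2-(3,4,5-trimethoxyphenyl)-2,3-dihydro-1-benzofuran-5-yl]prop-2-en-1-ol | COc1cc([C@@H]2Oc3ccc(/C=C/CO)cc3[C@H]2CO)cc(OC)c1OC | target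

Total step count: 6. Longest linear sequence: 6 (steps 1 to 6).

**Steps most likely to fail**

**Step 2.**
- What may go wrong: attack at the carbonyl carbon, or electron transfer, may take the place of conjugate addition. A proton may be lost from the first oxocarbenium ion before the hydroxyl captures it, or O1 may depart in place of methoxy, so that the ring aromatizes without closing. The acid may also ionize the benzylic C2–O bond.
- Fallback (known chemistry, from 1 back to 8): 1 is condensed with p-benzoquinone (ZnCl2, EtOH, reflux). This is a conjugate addition of the β-keto ester followed by cyclodehydration, and it gives ethyl 5-hydroxy-2-(3,4,5-trimethoxyphenyl)-1-benzofuran-3-carboxylate F1. Dissolving-metal reduction with Mg in MeOH saturates C2=C3, settles on the trans isomer and exchanges the ester alkyl group, giving racemic methyl trans-5-hydroxy-2-(3,4,5-trimethoxyphenyl)-2,3-dihydro-1-benzofuran-3-carboxylate F2. Preparative chromatography on a chiral stationary phase then delivers 8.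

**Step 3.**
- What may go wrong: reversible β-elimination of the aryloxide from the ester enolate (ring opening and reclosure) would erode the configuration at C2.
- Fallback (from 7 back to 12): the equilibration is moved to the aldehyde level and run without base.
  - 7 is triflated as in step 4 to ethyl (2R,3S)-5-{[(trifluoromethyl)sulfonyl]oxy}-2-(3,4,5-trimethoxyphenyl)-2,3-dihydro-1-benzofuran-3-carboxylate F3.
  - Reduction with iBu2AlH (1.1 equiv, toluene, −78 °C) gives (2R,3S)-3-formyl-2-(3,4,5-trimethoxyphenyl)-2,3-dihydro-1-benzofuran-5-yl trifluoromethanesulfonate F4.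
  - Mild acid (pyridinium p-toluenesulfonate, CH2Cl2) equilibrates F4 through its enol, where no enolate exists that could expel O1, to (2R,3R)-3-formyl-2-(3,4,5-trimethoxyphenyl)-2,3-dihydro-1-benzofuran-5-yl trifluoromethanesulfonate F5.
  - NaBH4 (MeOH, 0 °C) gives (2R,3S)-3-(hydroxymethyl)-2-(3,4,5-trimethoxyphenyl)-2,3-dihydro-1-benzofuran-5-yl trifluoromethanesulfonate F6.
  - Stille coupling with (E)-3-(tributylstannyl)prop-2-en-1-ol (Pd(PPh3)4, LiCl, dioxane, 90 °C) gives 12.

**Step 5.**
- What may go wrong: oxidative addition of the electron-rich aryl triflate may be slow, the triflate may suffer S–O cleavage in hot basic DMF, and the catalyst may decay before turnover.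
- Fallback (from 9 back to 12): the chain is brought in as a preformed vinyl metal instead of through alkene insertion. Stille coupling of 9 with (E)-3-(tributylstannyl)prop-2-en-1-ol (Pd(PPh3)4, LiCl, dioxane, 90 °C) gives methyl (2R,3R)-5-[(E)-3-hydroxyprop-1-en-1-yl]-2-(3,4,5-trimethoxyphenyl)-2,3-dihydro-1-benzofuran-3-carboxylate F7. Reduction of the remaining ester with iBu2AlH (CH2Cl2, −78 to 0 °C) gives 12.

**Further compounds**

F1 | step 2 | ethyl 5-hydroxy-2-(3,4,5-trimethoxyphenyl)-1-benzofuran-3-carboxylate | CCOC(=O)c1c(-c2cc(OC)c(OC)c(OC)c2)oc2ccc(O)cc12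
F2 | step 2 | racemic methyl trans-5-hydroxy-2-(3,4,5-trimethoxyphenyl)-2,3-dihydro-1-benzofuran-3-carboxylate (both enantiomers written) | COc1cc([C@@H]2Oc3ccc(O)cc3[C@H]2C(=O)OC)cc(OC)c1OC.COc1cc([C@H]2Oc3ccc(O)cc3[C@@H]2C(=O)OC)cc(OC)c1OC
F3 | step 3 | ethyl (2R,3S)-5-{[(trifluoromethyl)sulfonyl]oxy}-2-(3,4,5-trimethoxyphenyl)-2,3-dihydro-1-benzofuran-3-carboxylate | COc1cc([C@@H]2Oc3ccc(OS(=O)(=O)C(F)(F)F)cc3[C@@H]2C(=O)OCC)cc(OC)c1OC
F4 | step 3 | (2R,3S)-3-formyl-2-(3,4,5-trimethoxyphenyl)-2,3-dihydro-1-benzofuran-5-yl trifluoromethanesulfonate | COc1cc([C@@H]2Oc3ccc(OS(=O)(=O)C(F)(F)F)cc3[C@@H]2C=O)cc(OC)c1OC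
F5 | step 3 | (2R,3R)-3-formyl-2-(3,4,5-trimethoxyphenyl)-2,3-dihydro-1-benzofuran-5-yl trifluoromethanesulfonate | COc1cc([C@@H]2Oc3ccc(OS(=O)(=O)C(F)(F)F)cc3[C@H]2C=O)cc(OC)c1OC
F6 | step 3 | (2R,3S)-3-(hydroxymethyl)-2-(3,4,5-trimethoxyphenyl)-2,3-dihydro-1-benzofuran-5-yl trifluoromethanesulfonate | COc1cc([C@@H]2Oc3ccc(OS(=O)(=O)C(F)(F)F)cc3[C@H]2CO)cc(OC)c1OC
F7 | step 5 | methyl (2R,3R)-5-[(E)-3-hydroxyprop-1-en-1-yl]-2-(3,4,5-trimethoxyphenyl)-2,3-dihydro-1-benzofuran-3-carboxylate | COc1cc([C@@H]2Oc3ccc(/C=C/CO)cc3[C@H]2C(=O)OC)cc(OC)c1OC
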